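The benzene ring is built last instead of being bought. Its three substituted carbons (the C–OH carbon, the C–OMe carbon and the carbon bearing benzylic C1 of the tridecyl chain) are mutually meta. This is the pattern that a 3-alkylcyclobut-2-enone and an alkoxyacetylene deliver on heating. In one neutral thermal operation the cyclobutenone and methoxyacetylene form three ring C–C bonds and close the six-membered ring. The two oxygens emerge already differentiated: the ketone carbon becomes the free phenol and the alkyne brings OMe. The precursor is a four-membered enone whose C3 side chain already holds the (R)-acetoxy stereocentre, taken from (R)-epichlorohydrin.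

Key step: step 7

Assumption: commercial (R)-epichlorohydrin is taken as enantiopure, so it fixes the optical purity of the target; the ring CH of the transient alkenylcyclobutenone in the key step is a stereocentre of no consequence and is drawn undefined.

Step 1
Reactants: 1 (R)-epichlorohydrin; 2 decylmagnesium bromide
Product: 3 (R)-1-chlorotridecan-2-ol
Conditions: CuI (10 mol %), THF, −40 to −20 °C; sat. aq NH4Cl
Reagents that add atoms: none
Why: Copper-catalysed Grignard opening of a terminal epoxide proceeds by SN2 attack at the unsubstituted oxirane CH2 faster than chloride displacement at low temperature, and since no bond at the stereocentre is touched the (R) centre of 1 passes unchanged into 3 (ranking O > CH2Cl > alkyl keeps the descriptor).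

Step 2
Reactants: 3 (R)-1-chlorotridecan-2-ol; 4 lithium acetylide–ethylenediamine complex (LiC≡CH·H2NCH2CH2NH2)
Product: 6 (R)-pentadec-1-yn-4-ol, via (R)-2-undecyloxirane 5 (not isolated)
Conditions: 4 (3 equiv), DMSO–THF, 0 °C to rt; H2O
Reagents that add atoms: none
Why: One equivalent of acetylide deprotonates 3, the alkoxide closes to 5 by intramolecular Williamson displacement (3-exo-tet), and a second equivalent opens 5 by SN2 at its CH2 (epoxide alkynylation), so the C–O bond at the stereocentre persists throughout and (R) is retained.

Step 3
Reactants: 6 (R)-pentadec-1-yn-4-ol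
Product: 7 (R)-pentadec-1-yn-4-yl acetate
Conditions: Ac2O (1.5 equiv), pyridine, DMAP (5 mol %), CH2Cl2, 0 °C to rt
Reagents that add atoms: acetic anhydride, CC(=O)OC(C)=O
Why: DMAP-catalysed O-acetylation of a secondary alcohol occurs at oxygen with retention, installs the ester of the target for good, and removes the OH that would otherwise consume the acid chloride in step 4.

Step 4
Reactants: 7 (R)-pentadec-1-yn-4-yl acetate; 8 trichloroacetyl chloride
Product: 10 (R)-1-(4,4-dichloro-3-oxocyclobut-1-en-1-yl)tridecan-2-yl acetate, via dichloroketene 9 (not isolated)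
Conditions: 8 (2 equiv, slow addition), Zn–Cu couple (3 equiv), Et2O–DME, rt
Reagents that add atoms: none
Why: Zinc dechlorination of 8 releases dichloroketene slowly, and its [2+2] ketene–alkyne cycloaddition joins the electrophilic ketene carbonyl carbon to the terminal alkyne CH, so only the 3-alkyl-4,4-dichlorocyclobutenone should form while DME binds ZnCl2 and the acetate stays inert.

Step 5
Reactants: 10 (R)-1-(4,4-dichloro-3-oxocyclobut-1-en-1-yl)tridecan-2-yl acetate
Product: 11 (R)-1-(3-oxocyclobut-1-en-1-yl)tridecan-2-yl acetate
Conditions: Zn dust (5 equiv), AcOH (5 equiv), TMEDA (5 equiv), EtOH, 0 °C to rt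
Reagents that add atoms: none
Why: Reductive α-dehalogenation with zinc, each zinc enolate being protonated by the AcOH–TMEDA buffer, strips both chlorines under nearly neutral conditions established to spare the strained conjugated double bond of 3-alkylcyclobutenones, and the acetate centre is not involved.

Step 6
Reactants: 12 chloroacetaldehyde dimethyl acetal
Product: 14 methoxyacetylene, via sodium methoxyacetylide 13 (not isolated)
Conditions: NaNH2 (3.2 equiv), liq. NH3, −33 °C; evaporate NH3; sat. aq NaCl, −70 °C; distil into cold toluene, store cold over K2CO3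
Reagents that add atoms: none
Why: Twofold base-induced β-elimination (first MeOH, then HCl) followed by deprotonation gives acetylide 13, and cold aqueous protonation releases the volatile ynol ether, which is the standard alkoxyacetylene preparation from α-chloroacetals.

Step 7
Reactants: 11 (R)-1-(3-oxocyclobut-1-en-1-yl)tridecan-2-yl acetate; 14 methoxyacetylene
Product: 19 (R)-1-(3-hydroxy-5-methoxyphenyl)tridecan-2-yl acetate, via vinylketene 15 (not isolated), via alkenylcyclobutenone 16 (not isolated), via dienylketene 17 (not isolated), via cyclohexadienone 18 (not isolated)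
Conditions: 14 (3 equiv, toluene solution), toluene, base-washed sealed pressure tube, 80 °C, then 110 °C
Reagents that add atoms: none
Why: Danheiser benzannulation, a pericyclic cascade in which conrotatory 4π opening of 11 (cleaving the C(=O)–CH2 bond) gives vinylketene 15, [2+2] cycloaddition of its C=C=O unit with 14 gives 16, and a second 4π opening gives dienylketene 17. The benzene ring closes by disrotatory 6π electrocyclisation of 17, which joins the ketene carbon to the terminal =CH2, and cyclohexadienone 18 then tautomerises irreversibly to phenol 19. The closest known reaction type is this same annulation of simple 3-alkylcyclobutenones with alkoxyacetylenes, which gives 5-alkyl-3-alkoxyphenols. Regioselectivity is the only selectivity required, and the polarised ynol ether secures it: its unsubstituted nucleophilic carbon attacks the ketene carbonyl carbon, so OMe ends meta to OH and the C3 substituent of 11 ends meta to both. No lasting stereocentre is created (the ring CH of 16 vanishes on reopening, and because the openings are reversible only the geometry of 17 with ketene and vinyl cis goes on to close), and the acetate stereocentre lies outside the reacting π system and is untouched under neutral thermal conditions. The excess of 14 keeps 15 from being intercepted by the phenol as it accumulates.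

Compound list
1 | (R)-epichlorohydrin, (R)-2-(chloromethyl)oxirane | ClC[C@H]1CO1 | starting material
2 | decylmagnesium bromide | CCCCCCCCCC[Mg]Br | starting material
3 | (R)-1-chlorotridecan-2-ol | CCCCCCCCCCC[C@H](CCl)O | intermediate
4 | lithium acetylide–ethylenediamine complex | [Li+].[C-]#C.NCCN | starting material
5 | (R)-2-undecyloxirane | CCCCCCCCCCC[C@@H]1CO1 | intermediate
6 | (R)-pentadec-1-yn-4-ol | CCCCCCCCCCC[C@H](CC#C)O | intermediate
7 | (R)-pentadec-1-yn-4-yl acetate | CCCCCCCCCCC[C@H](CC#C)OC(C)=O | intermediate
8 | trichloroacetyl chloride | ClC(Cl)(Cl)C(Cl)=O | starting material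
9 | dichloroketene | ClC(Cl)=C=O | intermediate
10 | (R)-1-(4,4-dichloro-3-oxocyclobut-1-en-1-yl)tridecan-2-yl acetate | CCCCCCCCCCC[C@H](CC1=CC(=O)C1(Cl)Cl)OC(C)=O | intermediate
11 | (R)-1-(3-oxocyclobut-1-en-1-yl)tridecan-2-yl acetate | CCCCCCCCCCC[C@H](CC1=CC(=O)C1)OC(C)=O | intermediate
12 | chloroacetaldehyde dimethyl acetal, 2-chloro-1,1-dimethoxyethane | COC(CCl)OC | starting material
13 | sodium methoxyacetylide | [Na+].[C-]#COC | intermediate
14 | methoxyacetylene | COC#C | intermediate
15 | vinylketene, (R)-3-methylidene-1-oxohexadec-1-en-5-yl acetate | CCCCCCCCCCC[C@H](CC(=C)C=C=O)OC(C)=O | intermediate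
16 | alkenylcyclobutenone, (4R)-2-(2-methoxy-4-oxocyclobut-2-en-1-yl)pentadec-1-en-4-yl acetate, ring CH undefined | CCCCCCCCCCC[C@H](CC(=C)C1C(=O)C=C1OC)OC(C)=O | intermediate
17 | dienylketene, (3E,7R)-3-methoxy-5-methylidene-1-oxooctadeca-1,3-dien-7-yl acetate | CCCCCCCCCCC[C@H](CC(=C)/C=C(/OC)C=C=O)OC(C)=O | intermediate
18 | cyclohexadienone, (R)-1-(3-methoxy-5-oxocyclohexa-1,3-dien-1-yl)tridecan-2-yl acetate | CCCCCCCCCCC[C@H](CC1=CC(OC)=CC(=O)C1)OC(C)=O | intermediate
19 | (R)-1-(3-hydroxy-5-methoxyphenyl)tridecan-2-yl acetate | CCCCCCCCCCC[C@H](Cc1cc(O)cc(OC)c1)OC(C)=O | target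

Total step count: 7. Longest linear sequence: 6 (steps 1, 2, 3, 4, 5 and 7). Step 6 is a one-step side branch.

Steps most likely to fail

1. Step 7.
- **What may go wrong:** The ynol ether may self-condense at the temperature needed for ring opening, or the cascade may stall before the second ring opening. The vinylketene may also O-acylate the product phenol. That last process can be undone by a brief K2CO3/MeOH treatment at 0 °C, which cleaves aryl esters far faster than the secondary acetate.
- **Fallback (arene bought, not built):** It sets out from 3 and comes back at 19. Chlorohydrin 3 is closed with powdered NaOH in Et2O, and epoxide 5 is isolated this time. Commercial 3-bromo-5-methoxyphenol is benzylated (BnBr, K2CO3, acetone) to 1-(benzyloxy)-3-bromo-5-methoxybenzene F1. With Mg in THF this gives [3-(benzyloxy)-5-methoxyphenyl]magnesium bromide F2. CuI-catalysed opening of 5 at its CH2 terminus gives (R)-1-[3-(benzyloxy)-5-methoxyphenyl]tridecan-2-ol F3. Acetylation (Ac2O, pyridine, DMAP) gives (R)-1-[3-(benzyloxy)-5-methoxyphenyl]tridecan-2-yl acetate F4. Hydrogenolysis (H2, Pd/C, EtOAc) frees the phenol to give 19, and the homobenzylic acetate is not at risk.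

2. Step 4.
- **What may go wrong:** Dichloroketene may self-condense, or ZnCl2 may promote decomposition, faster than addition to an alkyne that the nearby acetoxy group deactivates inductively. Allylic migration of chlorine in the adduct is also possible.
- **Fallback (chlorine-free construction of the four-membered ring):** It sets out from 7 and comes back at 11, which also makes step 5 unnecessary. N,N-Dimethylacetamide is activated with Tf2O and 2,4,6-collidine in refluxing 1,2-dichloroethane to give N,N-dimethylketeniminium triflate F5, a much stronger electrophile than a ketene. Its [2+2] cycloaddition with the terminal alkyne of 7 follows the same polarity and gives (R)-[3-(2-acetoxytridecyl)cyclobut-2-en-1-ylidene]dimethylammonium triflate F6. Hydrolysis with aqueous NaHCO3 releases 11.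

3. Step 5.
- **What may go wrong:** Acetic acid may be lost by vinylogous E1cB elimination through the acidic CH2 flanked by the enone and the acetoxy carbon in the amine-containing medium. The ring double bond may migrate, or the strained enone may be over-reduced.
- **Fallback (poorer leaving group on oxygen during the zinc step, acetate installed afterwards without base):** It sets out from 6 and comes back at 11. Alcohol 6 is silylated (TBSCl, imidazole, DMF) to (R)-tert-butyldimethyl(pentadec-1-yn-4-yloxy)silane F7. Dichloroketene 9, generated from 8 as in step 4, gives (R)-3-[2-(tert-butyldimethylsilyloxy)tridecyl]-4,4-dichlorocyclobut-2-en-1-one F8. Zinc dechlorination as in step 5 gives (R)-3-[2-(tert-butyldimethylsilyloxy)tridecyl]cyclobut-2-en-1-one F9. Aqueous HF in MeCN frees (R)-3-(2-hydroxytridecyl)cyclobut-2-en-1-one F10. Lewis-acid-catalysed acetylation (Ac2O, Sc(OTf)3 cat., MeCN, −20 °C) gives 11 with the C–O bond intact.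

Further compounds
F1 | step 7 | 1-(benzyloxy)-3-bromo-5-methoxybenzene | COc1cc(Br)cc(OCc2ccccc2)c1
F2 | step 7 | [3-(benzyloxy)-5-methoxyphenyl]magnesium bromide | COc1cc([Mg]Br)cc(OCc2ccccc2)c1
F3 | step 7 | (R)-1-[3-(benzyloxy)-5-methoxyphenyl]tridecan-2-ol | CCCCCCCCCCC[C@H](Cc1cc(OC)cc(OCc2ccccc2)c1)O
F4 | step 7 | (R)-1-[3-(benzyloxy)-5-methoxyphenyl]tridecan-2-yl acetate | CCCCCCCCCCC[C@H](Cc1cc(OC)cc(OCc2ccccc2)c1)OC(C)=O
F5 | step 4 | N,N-dimethylketeniminium triflate | C=C=[N+](C)C.[O-]S(=O)(=O)C(F)(F)F
F6 | step 4 | (R)-[3-(2-acetoxytridecyl)cyclobut-2-en-1-ylidene]dimethylammonium triflate | CCCCCCCCCCC[C@H](CC1=CC(=[N+](C)C)C1)OC(C)=O.[O-]S(=O)(=O)C(F)(F)F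
F7 | step 5 | (R)-tert-butyldimethyl(pentadec-1-yn-4-yloxy)silane | CCCCCCCCCCC[C@H](CC#C)O[Si](C)(C)C(C)(C)C
F8 | step 5 | (R)-3-[2-(tert-butyldimethylsilyloxy)tridecyl]-4,4-dichlorocyclobut-2-en-1-one | CCCCCCCCCCC[C@H](CC1=CC(=O)C1(Cl)Cl)O[Si](C)(C)C(C)(C)C
F9 | step 5 | (R)-3-[2-(tert-butyldimethylsilyloxy)tridecyl]cyclobut-2-en-1-one | CCCCCCCCCCC[C@H](CC1=CC(=O)C1)O[Si](C)(C)C(C)(C)C
F10 | step 5 | (R)-3-(2-hydroxytridecyl)cyclobut-2-en-1-one | CCCCCCCCCCC[C@H](CC1=CC(=O)C1)O
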